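**Plan**

Numbering used below (eremophilane): ring A = C1–C5 and C10 (C3 carries the ester oxygen, C4 and C5 the methyls); ring B = C5–C10 (C6 is the CH2, C7 carries the isopropylidene, C8 is the ketone, C9 the enol carbon).
Retrosynthesis: first cut the C3 ester (alcohol 16 + acid 22); then cut ring B at C6–C7 and at C9–C10 in one stroke, which leaves the ring-A cyclopropanol 6 and the three-carbon bromo enone 12.
Enabling feature: C6 sits on the quaternary C5 next to C10, so it is the β-carbon of a C10 ketone with no β-hydrogen; cleaving the C10–C6 bond of a cyclopropanol delivers it as a stable alkylpalladium homoenolate. C7–C8–C9 is a ketone between an alkenyl carbon and an oxygenated CH2, so one piece is an electrophile at C7 (alkenyl bromide) and a nucleophile at C9 (enolate).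
Forward: ring A is bought, the cyclopropane is added and then opened; ring B closes by alkenylation at C6 and, in the same flask, aldol condensation C9/C10; the diester side chain is joined last and the enol is unmasked.
Stereochemistry: C3 is bought; C4 comes from cuprate addition anti to the C3 oxygen; C5 from methylene transfer anti to the C4 methyl; both Z alkenes come from angelic acid and from a trans-hydroalumination/iodination and are carried through with retention.

Key step: step 9

Remark: (R)-4-[(tert-butyldimethylsilyl)oxy]cyclohex-2-en-1-one (1) is taken as a purchasable enantiopure building block.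

**Route**

Step 1
Reactants: 1 (R)-4-[(tert-butyldimethylsilyl)oxy]cyclohex-2-en-1-one
Product: 2 (R)-4-[(tert-butyldimethylsilyl)oxy]-2-iodocyclohex-2-en-1-one
Conditions: I2, pyridine, CH2Cl2, 0 °C to rt
Reagents that add atoms: iodine, II
Why: α-Iodination of an enone by reversible conjugate addition of pyridine, iodination of the resulting enolate and elimination (Baylis–Hillman-type sequence), which does not touch the silyloxy stereocenter.

Step 2
Reactants: 2 (R)-4-[(tert-butyldimethylsilyl)oxy]-2-iodocyclohex-2-en-1-one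
Product: 3 (R)-4-[(tert-butyldimethylsilyl)oxy]-2-methylcyclohex-2-en-1-one
Conditions: SnMe4, PdCl2(PhCN)2 (5 mol %), AsPh3, CuI, NMP, 80 °C
Reagents that add atoms: tetramethylstannane, C[Sn](C)(C)C
Why: Stille coupling of an α-iodo enone with a non-basic methyl donor, so the γ-silyloxy enone is not enolised.

Step 3
Reactants: 3 (R)-4-[(tert-butyldimethylsilyl)oxy]-2-methylcyclohex-2-en-1-one
Product: 4 tert-butyl{[(1R,2R)-2,3-dimethyl-4-[(trimethylsilyl)oxy]cyclohex-3-en-1-yl]oxy}dimethylsilane
Conditions: Me2CuLi (from MeLi and CuI), Me3SiCl, Et3N, THF, −78 °C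
Reagents that add atoms: lithium dimethylcuprate, [Li+].C[Cu-]C; chlorotrimethylsilane, C[Si](C)(C)Cl
Why: Conjugate addition of Me2CuLi anti to the neighbouring silyloxy group should set the C4 methyl trans to the C3 oxygen, and silyl trapping fixes the enolate as the single tetrasubstituted enol ether.

Step 4
Reactants: 4 tert-butyl{[(1R,2R)-2,3-dimethyl-4-[(trimethylsilyl)oxy]cyclohex-3-en-1-yl]oxy}dimethylsilane
Product: 6 (1S,4R,5R,6R)-4-[(tert-butyldimethylsilyl)oxy]-5,6-dimethylbicyclo[4.1.0]heptan-1-ol, via trimethylsilyl ether 5 (not isolated)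
Conditions: Et2Zn, CH2I2, CH2Cl2, 0 °C to rt; then K2CO3 (cat.), MeOH, 0 °C
Reagents that add atoms: diiodomethane, ICI
Why: Simmons–Smith cyclopropanation (Furukawa variant) of the electron-rich enol ether should occur on the face opposite the adjacent allylic methyl, the face on which electrophiles also attack such enolates, which sets the quaternary C5 with the new CH2 cis to the silyloxy group, and mild methanolysis then removes only the trimethylsilyl group.

Step 5
Reactants: 7 methyl glycolate
Product: 8 methyl 2-(methoxymethoxy)acetate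
Conditions: MeOCH2Cl, i-Pr2NEt, CH2Cl2, 0 °C to rt
Reagents that add atoms: chloromethyl methyl ether, COCCl
Why: O-Alkylation of the primary alcohol with a reactive α-chloro ether (acetal protection) under amine base.

Step 6
Reactants: 8 methyl 2-(methoxymethoxy)acetate
Product: 9 N-methoxy-2-(methoxymethoxy)-N-methylacetamide
Conditions: MeNHOMe·HCl, i-PrMgCl, THF, −20 °C
Reagents that add atoms: N,O-dimethylhydroxylamine hydrochloride, CNOC.Cl
Why: Aminolysis of the ester by the magnesium amide of N,O-dimethylhydroxylamine (Weinreb amide formation).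

Step 7
Reactants: 9 N-methoxy-2-(methoxymethoxy)-N-methylacetamide
Product: 10 1-(methoxymethoxy)-4-methylpent-3-en-2-one
Conditions: Me2C=CHMgBr, THF, 0 °C; aq. NH4Cl
Reagents that add atoms: 2-methylprop-1-enylmagnesium bromide, CC(C)=C[Mg]Br
Why: Weinreb ketone synthesis, in which the chelated tetrahedral intermediate prevents a second addition.

Step 8
Reactants: 10 1-(methoxymethoxy)-4-methylpent-3-en-2-one
Product: 12 3-bromo-1-(methoxymethoxy)-4-methylpent-3-en-2-one, via dibromide 11 (not isolated)
Conditions: Br2, CH2Cl2, 0 °C; then Et3N, 0 °C to rt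
Reagents that add atoms: bromine, BrBr
Why: Bromine addition to the enone followed by amine-induced dehydrobromination through the acidic α-hydrogen is the standard route to a 2-bromo enone, and the amine also keeps the medium non-acidic for the acetal.

Step 9
Reactants: 6 (1S,4R,5R,6R)-4-[(tert-butyldimethylsilyl)oxy]-5,6-dimethylbicyclo[4.1.0]heptan-1-ol; 12 3-bromo-1-(methoxymethoxy)-4-methylpent-3-en-2-one
Product: 15 (4aR,5R,6R)-6-[(tert-butyldimethylsilyl)oxy]-1-(methoxymethoxy)-4a,5-dimethyl-3-(propan-2-ylidene)-4,4a,5,6,7,8-hexahydronaphthalen-2(3H)-one, via 1,5-diketone 13 (not isolated), via ketol 14 (not isolated)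
Conditions: Pd(OAc)2 (5 mol %), XPhos (10 mol %), Cs2CO3, toluene, 80 °C; then KOt-Bu, t-BuOH, 50 °C (same flask)
Reagents that add atoms: none
Why: Proposed new method: zerovalent palladium inserts into the C–Br bond of 12, the caesium alkoxide of 6 binds to the divalent palladium centre and β-carbon elimination opens the cyclopropane at its C(OH)–CH2 bond to a β-keto alkylpalladium homoenolate, which cannot undergo β-hydride elimination because the neighbouring carbon is quaternary, and reductive elimination forms the C6–C7 bond of diketone 13; KOt-Bu then enolises the CH2 that carries the methoxymethoxy group (C9), which adds to the ring-A ketone (C10), and ketol 14 loses water to give the C9=C10 bond. The closest known reaction types are the palladium-catalysed ring-opening cross-coupling of cyclopropanols with aryl halides and the aldol-condensation half of a Robinson annulation, and what is new is the 2-bromo enone as coupling partner with annulation in the same flask. Ring B closes by a 6-(enolexo)-exo-trig aldol addition followed by E1cB dehydration. No stereocenter is formed, and none of the bonds at the quaternary C5 set in step 4 breaks. The step needs cleavage of the cyclopropane bond to CH2 and not of the ring-fusion bond, which palladium secures by forming the less substituted alkyl–metal bond, and it needs aldol closure through C9 and not through the ring-A CH2 or an isopropylidene methyl, which is secured because the alkoxy group makes C9–H the most acidic site and only this ketol can dehydrate to a conjugated dienone (the bridged ketol from the ring-A enolate cannot, by Bredt's rule).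

Step 10
Reactants: 15 (4aR,5R,6R)-6-[(tert-butyldimethylsilyl)oxy]-1-(methoxymethoxy)-4a,5-dimethyl-3-(propan-2-ylidene)-4,4a,5,6,7,8-hexahydronaphthalen-2(3H)-one
Product: 16 (4aR,5R,6R)-6-hydroxy-1-(methoxymethoxy)-4a,5-dimethyl-3-(propan-2-ylidene)-4,4a,5,6,7,8-hexahydronaphthalen-2(3H)-one
Conditions: Bu4NF, AcOH, THF, rt
Reagents that add atoms: none
Why: Fluoride-mediated cleavage of the secondary silyl ether, buffered with acetic acid so that the dienone is not deprotonated and the methoxymethyl enol ether stays in place.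

Step 11
Reactants: 17 but-2-yn-1-ol
Product: 19 (Z)-3-iodobut-2-en-1-ol, via cyclic alkenylaluminate 18 (not isolated)
Conditions: NaAlH2(OCH2CH2OMe)2, THF, 0 °C to rt; then I2, THF, −78 °C
Reagents that add atoms: iodine, II
Why: Hydroxyl-directed trans-hydroalumination gives a five-membered alkenylaluminate whose C–Al bond is cleaved by iodine with retention, which fixes iodine cis to the CH2OH group (Z).

Step 12
Reactants: 19 (Z)-3-iodobut-2-en-1-ol; 20 angelic acid [(Z)-2-methylbut-2-enoic acid]
Product: 21 (Z)-3-iodobut-2-en-1-yl (Z)-2-methylbut-2-enoate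
Conditions: PPh3, DIAD, THF, 0 °C to rt
Reagents that add atoms: none
Why: Mitsunobu esterification, in which the carboxylate attacks the primary allylic alkoxyphosphonium ion, so angelic acid is never turned into an activated acyl species and its Z double bond should not isomerise.

Step 13
Reactants: 21 (Z)-3-iodobut-2-en-1-yl (Z)-2-methylbut-2-enoate
Product: 22 (Z)-2-methyl-4-{[(Z)-2-methylbut-2-enoyl]oxy}but-2-enoic acid
Conditions: Pd(OAc)2 (5 mol %), CO (1 atm), Et3N, DMF/H2O, rt to 40 °C
Reagents that add atoms: carbon monoxide, [C-]#[O+]; water, O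
Why: Palladium-catalysed hydroxycarbonylation of an alkenyl iodide proceeds with retention of alkene geometry, and because the allylic oxygen is already acylated the Z-configured γ-oxy acid cannot lactonise.

Step 14
Reactants: 16 (4aR,5R,6R)-6-hydroxy-1-(methoxymethoxy)-4a,5-dimethyl-3-(propan-2-ylidene)-4,4a,5,6,7,8-hexahydronaphthalen-2(3H)-one; 22 (Z)-2-methyl-4-{[(Z)-2-methylbut-2-enoyl]oxy}but-2-enoic acid
Product: 24 6-O-acyl derivative of 16 (acyl = (Z)-2-methyl-4-{[(Z)-2-methylbut-2-enoyl]oxy}but-2-enoyl), via mixed anhydride 23 (not isolated)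
Conditions: 2,4,6-trichlorobenzoyl chloride, Et3N, toluene, rt; then 16, toluene, 70 °C (no DMAP)
Reagents that add atoms: none
Why: Yamaguchi esterification through the mixed anhydride, run without a nucleophilic catalyst as is usual for angelate-type acids to avoid Z-to-E isomerisation, acylates the equatorial C3 hydroxyl with retention because only the O–H bond is involved.

Step 15
Reactants: 24 6-O-acyl derivative of 16 (acyl = (Z)-2-methyl-4-{[(Z)-2-methylbut-2-enoyl]oxy}but-2-enoyl)
Product: 25 (4aR,5R,6R)-1,6-dihydroxy-4a,5-dimethyl-3-(propan-2-ylidene)-4,4a,5,6,7,8-hexahydronaphthalen-2(3H)-one 6-[(Z)-2-methyl-4-{[(Z)-2-methylbut-2-enoyl]oxy}but-2-enoate] (CNP0301409.1)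
Conditions: CF3CO2H, CH2Cl2, H2O (trace), 0 °C
Reagents that add atoms: none
Why: Acid-catalysed cleavage of the methoxymethyl acetal on the enol oxygen releases the diosphenol (the stable enol form of the 8,9-diketone) under conditions that should neither hydrolyse nor isomerise the two Z enoate esters.

**Compound list**

1 | (R)-4-[(tert-butyldimethylsilyl)oxy]cyclohex-2-en-1-one | O=C1C=C[C@H](O[Si](C)(C)C(C)(C)C)CC1 | starting material
2 | (R)-4-[(tert-butyldimethylsilyl)oxy]-2-iodocyclohex-2-en-1-one | O=C1C(I)=C[C@H](O[Si](C)(C)C(C)(C)C)CC1 | intermediate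
3 | (R)-4-[(tert-butyldimethylsilyl)oxy]-2-methylcyclohex-2-en-1-one | O=C1C(C)=C[C@H](O[Si](C)(C)C(C)(C)C)CC1 | intermediate
4 | tert-butyl{[(1R,2R)-2,3-dimethyl-4-[(trimethylsilyl)oxy]cyclohex-3-en-1-yl]oxy}dimethylsilane (ring methyl trans to the silyloxy group) | C[Si](C)(C)OC1=C(C)[C@@H](C)[C@H](O[Si](C)(C)C(C)(C)C)CC1 | intermediate
5 | O-trimethylsilyl ether of 6 (cyclopropane CH2 cis to the tert-butyldimethylsilyloxy group, trans to the neighbouring methyl) | C[Si](C)(C)O[C@@]12C[C@]1(C)[C@@H](C)[C@H](O[Si](C)(C)C(C)(C)C)CC2 | intermediate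
6 | (1S,4R,5R,6R)-4-[(tert-butyldimethylsilyl)oxy]-5,6-dimethylbicyclo[4.1.0]heptan-1-ol | O[C@@]12C[C@]1(C)[C@@H](C)[C@H](O[Si](C)(C)C(C)(C)C)CC2 | intermediate
7 | methyl glycolate | COC(=O)CO | starting material
8 | methyl 2-(methoxymethoxy)acetate | COCOCC(=O)OC | intermediate
9 | N-methoxy-2-(methoxymethoxy)-N-methylacetamide | COCOCC(=O)N(C)OC | intermediate
10 | 1-(methoxymethoxy)-4-methylpent-3-en-2-one | COCOCC(=O)C=C(C)C | intermediate
11 | 3,4-dibromo-1-(methoxymethoxy)-4-methylpentan-2-one (racemic) | COCOCC(=O)C(Br)C(C)(C)Br | intermediate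
12 | 3-bromo-1-(methoxymethoxy)-4-methylpent-3-en-2-one | COCOCC(=O)C(Br)=C(C)C | intermediate
13 | (2R,3R,4R)-4-[(tert-butyldimethylsilyl)oxy]-2-[4-(methoxymethoxy)-3-oxo-2-(propan-2-ylidene)butyl]-2,3-dimethylcyclohexan-1-one | COCOCC(=O)C(=C(C)C)C[C@]1(C)[C@@H](C)[C@H](O[Si](C)(C)C(C)(C)C)CCC1=O | intermediate
14 | (4aR,5R,6R)-6-[(tert-butyldimethylsilyl)oxy]-8a-hydroxy-1-(methoxymethoxy)-4a,5-dimethyl-3-(propan-2-ylidene)octahydronaphthalen-2(1H)-one (mixture at C1 and C8a) | COCOC1C(=O)C(=C(C)C)C[C@]2(C)[C@@H](C)[C@H](O[Si](C)(C)C(C)(C)C)CCC12O | intermediate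
15 | (4aR,5R,6R)-6-[(tert-butyldimethylsilyl)oxy]-1-(methoxymethoxy)-4a,5-dimethyl-3-(propan-2-ylidene)-4,4a,5,6,7,8-hexahydronaphthalen-2(3H)-one | CC(C)(C)[Si](C)(C)O[C@@H]1CCC2=C(OCOC)C(=O)C(=C(C)C)C[C@]2(C)[C@H]1C | intermediate
16 | (4aR,5R,6R)-6-hydroxy-1-(methoxymethoxy)-4a,5-dimethyl-3-(propan-2-ylidene)-4,4a,5,6,7,8-hexahydronaphthalen-2(3H)-one | O[C@@H]1CCC2=C(OCOC)C(=O)C(=C(C)C)C[C@]2(C)[C@H]1C | intermediate
17 | but-2-yn-1-ol | CC#CCO | starting material
18 | sodium 2,2-bis(2-methoxyethoxy)-3-methyl-2,5-dihydro-1,2-oxaaluminol-2-uide (cyclic alkenylaluminate) | [Na+].CC1=CCO[Al-]1(OCCOC)OCCOC | intermediate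
19 | (Z)-3-iodobut-2-en-1-ol | C/C(I)=C/CO | intermediate
20 | angelic acid, (Z)-2-methylbut-2-enoic acid | C/C=C(/C)C(=O)O | starting material
21 | (Z)-3-iodobut-2-en-1-yl (Z)-2-methylbut-2-enoate | C/C=C(/C)C(=O)OC/C=C(/C)I | intermediate
22 | (Z)-2-methyl-4-{[(Z)-2-methylbut-2-enoyl]oxy}but-2-enoic acid | C/C=C(/C)C(=O)OC/C=C(/C)C(=O)O | intermediate
23 | mixed anhydride of 22 with 2,4,6-trichlorobenzoic acid | C/C=C(/C)C(=O)OC/C=C(/C)C(=O)OC(=O)c1c(Cl)cc(Cl)cc1Cl | intermediate
24 | ester of alcohol 16 (at its 6-hydroxyl) with acid 22; methoxymethyl ether of the target | C/C=C(/C)C(=O)OC/C=C(/C)C(=O)O[C@@H]1CCC2=C(OCOC)C(=O)C(=C(C)C)C[C@]2(C)[C@H]1C | intermediate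
25 | (4aR,5R,6R)-1,6-dihydroxy-4a,5-dimethyl-3-(propan-2-ylidene)-4,4a,5,6,7,8-hexahydronaphthalen-2(3H)-one 6-[(Z)-2-methyl-4-{[(Z)-2-methylbut-2-enoyl]oxy}but-2-enoate], CNP0301409.1 | C/C=C(/C)C(=O)OC/C=C(/C)C(=O)O[C@@H]1CCC2=C(O)C(=O)C(=C(C)C)C[C@]2(C)[C@H]1C | target

**Count and risks**

Total step count: 15. Longest linear sequence: 8 steps (steps 1, 2, 3, 4, 9, 10, 14 and 15).

Steps most likely to fail:

1. Step 9. The alkylpalladium homoenolate may be protonated before it couples (simple ring opening of 6 to the methyl ketone), or reductive elimination between a neopentyl-type alkyl group and a tetrasubstituted alkenyl group may be too slow. The fallback uses known chemistry (Robinson annulation with an alkoxymethyl vinyl ketone, then aldol addition to acetone and dehydration); it sets out from 4 and comes back at 15. Weinreb amide 9 and CH2=CHMgBr would give 1-(methoxymethoxy)but-3-en-2-one F1 as the Michael acceptor. Enol ether 4 would be converted with MeLi into its lithium enolate, which should add to F1 anti to the C4 methyl and give (2R,3R,4R)-4-[(tert-butyldimethylsilyl)oxy]-2-[4-(methoxymethoxy)-3-oxobutyl]-2,3-dimethylcyclohexan-1-one F2 as the 1,5-diketone. NaOMe in MeOH would close ring B by aldol condensation to (4aR,5R,6R)-6-[(tert-butyldimethylsilyl)oxy]-1-(methoxymethoxy)-4a,5-dimethyl-4,4a,5,6,7,8-hexahydronaphthalen-2(3H)-one F3 as the bicyclic enone. Kinetic deprotonation of F3 at C7 with LiN(i-Pr)2, then ZnCl2 and acetone, would give (4aR,5R,6R)-6-[(tert-butyldimethylsilyl)oxy]-3-(2-hydroxypropan-2-yl)-1-(methoxymethoxy)-4a,5-dimethyl-4,4a,5,6,7,8-hexahydronaphthalen-2(3H)-one F4 as a mixture at C3, and dehydration of F4 (MsCl, Et3N; then DBU) would give 15.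

2. Step 4. The acid-labile trimethylsilyl enol ether may be cleaved by zinc iodide before methylene transfer, or methylene transfer to the tetrasubstituted alkene may show poor facial selectivity. The fallback sets out from 4 and comes back at 6. MeLi would give the regiodefined lithium enolate, whose C-alkylation with CH2I2 anti to the C4 methyl (the classical sense for such enolates) should give (2R,3R,4R)-4-[(tert-butyldimethylsilyl)oxy]-2-(iodomethyl)-2,3-dimethylcyclohexan-1-one F5 as a β-iodo ketone. SmI2 in THF would then close the three-membered ring of F5 by reductive 1,3-cyclisation onto the ketone to give 6.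

3. Step 13. Zerovalent palladium may ionise the allylic angelate in competition with carbonylation, with loss of the ester or lactonisation of the product. The fallback avoids palladium; it sets out from 19 and comes back at 22. Silylation of 19 (t-BuMe2SiCl, imidazole) would give (Z)-tert-butyl[(3-iodobut-2-en-1-yl)oxy]dimethylsilane F6 as the protected iodide. Iodine–lithium exchange on F6 (t-BuLi, Et2O, −78 °C) and trapping with Boc2O would give tert-butyl (Z)-4-[(tert-butyldimethylsilyl)oxy]-2-methylbut-2-enoate F7 with the alkene geometry retained. HF·pyridine would then give tert-butyl (Z)-4-hydroxy-2-methylbut-2-enoate F8 whose bulky ester resists lactonisation. Mitsunobu esterification of F8 with 20 would give tert-butyl (Z)-2-methyl-4-{[(Z)-2-methylbut-2-enoyl]oxy}but-2-enoate F9 as the diester, and CF3CO2H in CH2Cl2 would convert F9 into 22.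

**Further compounds**

F1 | step 9 | 1-(methoxymethoxy)but-3-en-2-one | COCOCC(=O)C=C
F2 | step 9 | (2R,3R,4R)-4-[(tert-butyldimethylsilyl)oxy]-2-[4-(methoxymethoxy)-3-oxobutyl]-2,3-dimethylcyclohexan-1-one | COCOCC(=O)CC[C@]1(C)[C@@H](C)[C@H](O[Si](C)(C)C(C)(C)C)CCC1=O
F3 | step 9 | (4aR,5R,6R)-6-[(tert-butyldimethylsilyl)oxy]-1-(methoxymethoxy)-4a,5-dimethyl-4,4a,5,6,7,8-hexahydronaphthalen-2(3H)-one | CC(C)(C)[Si](C)(C)O[C@@H]1CCC2=C(OCOC)C(=O)CC[C@]2(C)[C@H]1C
F4 | step 9 | (4aR,5R,6R)-6-[(tert-butyldimethylsilyl)oxy]-3-(2-hydroxypropan-2-yl)-1-(methoxymethoxy)-4a,5-dimethyl-4,4a,5,6,7,8-hexahydronaphthalen-2(3H)-one | CC(C)(C)[Si](C)(C)O[C@@H]1CCC2=C(OCOC)C(=O)C(C(C)(C)O)C[C@]2(C)[C@H]1C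
F5 | step 4 | (2R,3R,4R)-4-[(tert-butyldimethylsilyl)oxy]-2-(iodomethyl)-2,3-dimethylcyclohexan-1-one | IC[C@]1(C)[C@@H](C)[C@H](O[Si](C)(C)C(C)(C)C)CCC1=O
F6 | step 13 | (Z)-tert-butyl[(3-iodobut-2-en-1-yl)oxy]dimethylsilane | C/C(I)=C/CO[Si](C)(C)C(C)(C)C
F7 | step 13 | tert-butyl (Z)-4-[(tert-butyldimethylsilyl)oxy]-2-methylbut-2-enoate | C/C(=C/CO[Si](C)(C)C(C)(C)C)C(=O)OC(C)(C)C
F8 | step 13 | tert-butyl (Z)-4-hydroxy-2-methylbut-2-enoate | C/C(=C/CO)C(=O)OC(C)(C)C
F9 | step 13 | tert-butyl (Z)-2-methyl-4-{[(Z)-2-methylbut-2-enoyl]oxy}but-2-enoate | C/C=C(/C)C(=O)OC/C=C(/C)C(=O)OC(C)(C)C
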